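**Assumptions (one line each)**
- Compounds 1, 5, 7 and 11 are commercial building blocks. Simple reagents that add atoms (NBS, TIPSCl, B2pin2, TBSOTf) are given only in the "Reagents" line and are not numbered.
- The target's carbinol is (S). CIP priorities are OH > butenolide C3 (its branch carries O,O,O) > aryl > H, and the SMILES `[C@H]` with neighbour order (Ar, H, O, C3) works out to S.
- The exocyclic alkene in the target is Z, with the aryl cis to the ring O. This is the thermodynamic geometry of rubrolide-type butenolides.
- By MIB I mean the enantiomer that gives the (S)-alcohol. The ligand enantiomer would need to be confirmed experimentally.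

**Retrosynthesis**
1. The target comes from global desilylation of the bis-TIPS phenol ether **12**.
2. The C3–CH(OH)Ar bond and the (S) stereocentre come from a catalytic enantioselective addition of a 3-metallo-butenolide (from vinyl bromide **10**) to aldehyde **11**. This is the new step.
3. The Z-5-arylidene comes from a vinylogous Mukaiyama aldol and E1cB elimination on the 4-aryl-3-bromobutenolide **8** with aldehyde **6**.
4. **8** comes from a C4-selective Suzuki coupling of commercial 3,4-dibromofuranone **7** with the arylboronate **4**, which is made from 4-iodophenol.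
5. No ring is constructed. The lactone ring is carried in from **7** and the arenes are pre-formed.

## Route

**Step 1**
Reactants: 1 (4-iodophenol)
Product: 2 (2-bromo-4-iodophenol)
Conditions: NBS (1.0 equiv), i-Pr2NH (10 mol %), CH2Cl2, 0 °C → rt
Reagents that add atoms: NBS, `O=C1CCC(=O)N1Br`
Why: The amine-mediated electrophilic bromination of a para-blocked phenol is ortho-selective and gives the mono-bromide. No stereocentre is involved.

**Step 2**
Reactants: 2
Product: 3 ((2-bromo-4-iodophenoxy)triisopropylsilane)
Conditions: TIPSCl (1.2 equiv), imidazole, DMF, rt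
Reagents that add atoms: TIPSCl, `CC(C)[Si](Cl)(C(C)C)C(C)C`
Why: Silylation gives a phenol protecting group that survives Suzuki, DBU and Grignard conditions (TIPS is more robust than TBS here).

**Step 3**
Reactants: 3
Product: 4 (triisopropyl[2-bromo-4-(Bpin)phenoxy]silane)
Conditions: B2pin2 (1.1 equiv), PdCl2(dppf) (3 mol %), KOAc, DMSO, 50 °C
Reagents that add atoms: B2pin2, `CC1(C)OB(OC1(C)C)B1OC(C)(C)C(C)(C)O1`
Why: Miyaura borylation is chemoselective because oxidative addition into C–I is much faster than into the hindered ortho C–Br at mild temperature.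

**Step 4**
Reactants: 5 (3-bromo-4-hydroxybenzaldehyde)
Product: 6 (3-bromo-4-(TIPSO)benzaldehyde)
Conditions: TIPSCl (1.2 equiv), imidazole, DMF, rt
Reagents that add atoms: TIPSCl, `CC(C)[Si](Cl)(C(C)C)C(C)C`
Why: Standard phenol silylation.

**Step 5**
Reactants: 4 (arylBpin) and 7 (3,4-dibromofuran-2(5H)-one)
Product: 8 (3-bromo-4-[3-bromo-4-(TIPSO)phenyl]furan-2(5H)-one)
Conditions: Pd(PPh3)4 (5 mol %), Ag2O (1.5 equiv), THF, 60 °C
Reagents that add atoms: none
Why: Suzuki–Miyura coupling occurs selectively at C4, the β-carbon of the enoate, which is more electrophilic toward oxidative addition than C3. The mild Ag2O conditions avoid lactone opening.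

**Step 6**
Reactants: 8 and 6
Product: 9 (5-[(TBSO)(3-bromo-4-TIPSO-phenyl)methyl]-3-bromo-4-aryl-furan-2(5H)-one, a diastereomeric mixture; both new stereocentres are destroyed in Step 7)
Conditions: TBSOTf (1.3 equiv), Et3N, CH2Cl2, 0 °C, 30 min (gives the 2-silyloxyfuran in situ); then 6 (1.2 equiv), BF3·OEt2, −78 → −40 °C
Reagents that add atoms: TBSOTf, `CC(C)(C)[Si](C)(C)OS(=O)(=O)C(F)(F)F` (TBS ends up on the new carbinol oxygen)
Why: Vinylogous Mukaiyama aldol of the 2-silyloxyfuran occurs at C5 (the γ-position).

**Step 7**
Reactants: 9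
Product: 10 ((Z)-3-bromo-4-[3-bromo-4-(TIPSO)phenyl]-5-[3-bromo-4-(TIPSO)benzylidene]furan-2(5H)-one)
Conditions: DBU (3 equiv), CH2Cl2, 25 °C, dark
Reagents that add atoms: none (TBSOH is lost)
Why: The C5–H is acidic because deprotonation gives an aromatic furanolate. E1cB loss of the β-silyloxy group then gives the thermodynamically favoured Z-arylidene (aryl cis to ring O), which sets the alkene geometry.

**Step 8 (key step, sets the carbinol stereocentre)**
Reactants: 10 and 11 (3,5-dibromo-4-methoxybenzaldehyde)
Product: 12 ((S)-carbinol, bis-TIPS ether)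
Conditions: (i) i-PrMgCl·LiCl (1.1 equiv), THF, −40 °C, 30 min; (ii) ZnCl2 (1.1 equiv), −40 → 0 °C, then Et2Zn (1.0 equiv) and 1,4-dioxane (5 equiv); (iii) MIB (20 mol %, enantiomer chosen for the (S) configuration of 12), 11 (1.5 equiv), toluene/THF, −20 °C, 24 h; NH4Cl quench
Reagents that add atoms: none (Mg and Zn leave as salts; only H is added on workup)
Why: Proposed new method: catalytic asymmetric addition of a tetrasubstituted, lactone-embedded α-alkenylzinc (made by chemoselective vinyl-Br/Mg exchange, then Zn transmetalation) to an aryl aldehyde.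
- Mechanism: the MIB–zinc alkoxide binds the aldehyde and the alkenyl–Zn–Et in a bimetallic Noyori-type transition state. The alkenyl group is transferred to one aldehyde face, and Et acts as a slow-transferring dummy group.
- Closest known chemistry: amino-alcohol-catalysed aryl/alkenylzinc addition to aldehydes.
- Chemoselectivity: the activated α-carbonyl vinyl bromide exchanges well before the two deactivated aryl bromides and the aryl–OTIPS groups, and there are no acidic protons.

**Step 9**
Reactants: 12
Product: 13 (target)
Conditions: TBAF·3H2O (2.5 equiv), AcOH (5 equiv), THF, 0 °C → rt, dark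
Reagents that add atoms: none
Why: Fluoride cleaves the aryl–OTIPS ethers. AcOH buffering prevents lactone opening and epimerisation. The carbinol is not acidic, so the (S) centre and the Z-alkene are untouched.

**Checks**
- The target has a 3-bromo-4-hydroxyphenyl at C4, a Z-(3-bromo-4-hydroxybenzylidene) at C5, and a C3 CH(OH)(3,5-dibromo-4-methoxyphenyl) in (S) configuration. **13** matches all of these.
- All three phenols are protected and all Br atoms are retained through Steps 2–8. The only stereocentre is set in Step 8 and is not touched afterwards.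

## Compound list

| # | Name | SMILES | Role |
|---|---|---|---|
| 1 | 4-iodophenol | `Oc1ccc(I)cc1` | starting material |
| 2 | 2-bromo-4-iodophenol | `Oc1ccc(I)cc1Br` | intermediate |
| 3 | (2-bromo-4-iodophenoxy)triisopropylsilane | `CC(C)[Si](C(C)C)(C(C)C)Oc1ccc(I)cc1Br` | intermediate |
| 4 | triisopropyl[2-bromo-4-(Bpin)phenoxy]silane | `CC(C)[Si](C(C)C)(C(C)C)Oc1ccc(B2OC(C)(C)C(C)(C)O2)cc1Br` | intermediate |
| 5 | 3-bromo-4-hydroxybenzaldehyde | `O=Cc1ccc(O)c(Br)c1` | starting material |
| 6 | 3-bromo-4-(TIPSO)benzaldehyde | `O=Cc1ccc(O[Si](C(C)C)(C(C)C)C(C)C)c(Br)c1` | intermediate |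
| 7 | 3,4-dibromofuran-2(5H)-one | `O=C1OCC(Br)=C1Br` | starting material |
| 8 | 3-bromo-4-[3-bromo-4-(TIPSO)phenyl]furan-2(5H)-one | `O=C1OCC(c2ccc(O[Si](C(C)C)(C(C)C)C(C)C)c(Br)c2)=C1Br` | intermediate |
| 9 | aldol O-TBS adduct (diastereomeric mixture) | `O=C1OC(C(O[Si](C)(C)C(C)(C)C)c2ccc(O[Si](C(C)C)(C(C)C)C(C)C)c(Br)c2)C(c2ccc(O[Si](C(C)C)(C(C)C)C(C)C)c(Br)c2)=C1Br` | intermediate |
| 10 | (Z)-3-bromo-4-aryl-5-arylidene butenolide (bis-TIPS) | `O=C1C(Br)=C(c2ccc(O[Si](C(C)C)(C(C)C)C(C)C)c(Br)c2)/C(=C/c2ccc(O[Si](C(C)C)(C(C)C)C(C)C)c(Br)c2)O1` | intermediate |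
| 11 | 3,5-dibromo-4-methoxybenzaldehyde | `COc1c(Br)cc(C=O)cc1Br` | starting material |
| 12 | (S)-carbinol, bis-TIPS ether | `COc1c(Br)cc([C@H](O)C2=C(c3ccc(O[Si](C(C)C)(C(C)C)C(C)C)c(Br)c3)/C(=C/c3ccc(O[Si](C(C)C)(C(C)C)C(C)C)c(Br)c3)OC2=O)cc1Br` | intermediate |
| 13 | target (CID71459453) | `COc1c(Br)cc([C@H](O)C2=C(c3ccc(O)c(Br)c3)/C(=C/c3ccc(O)c(Br)c3)OC2=O)cc1Br` | target |

**Total steps:** 9. **Longest linear sequence:** 8 (Steps 1, 2, 3, 5, 6, 7, 8, 9; Step 4 is a parallel branch).

**Three steps most likely to fail**
1. **Step 8 (proposed new method).**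
   - Risks: the hindered, electron-poor tetrasubstituted alkenylzinc may be unreactive or give low ee. Et transfer or attack of i-PrMgCl on the lactone could also compete.
   - Fallback (known chemistry): form racemic **12** by i-PrMgCl·LiCl exchange and addition of **11** without the catalyst. Oxidise with DMP to the 3-aroyl butenolide, then apply Ru-TsDPEN asymmetric transfer hydrogenation (HCO2H/Et3N) or CBS reduction to set (S). Choose the catalyst enantiomer that gives (S).
2. **Steps 6–7 (vinylogous aldol, then E1cB to the Z-arylidene).**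
   - Risks: poor conversion, E/Z mixtures, or sluggish loss of the silyloxy group.
   - Fallback: change the order of bond formation. Do the aldol condensation of **6** with the simple 3,4-dibromofuranone **7** first, then the C4-selective Suzuki coupling with **4**, then continue with Step 8.
3. **Step 5 (Suzuki of a bromo-bearing boronate).**
   - Risks: boronate self-coupling and lactone ring-opening.
   - Fallback: drop boron. Convert **3** to the arylzinc by i-PrMgCl·LiCl I/Mg exchange and ZnCl2, then do a Negishi coupling at C4 of **7**.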